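**Assumption:** chroman numbering O1, C2 (aryl), C4 (side chain); the SMILES is read as (2R,4S), i.e. 2,4-trans, with a (2R)-carbinol in the side chain. TBS = tert-butyldimethylsilyl; primed locants are those of the chalcone ring A (C1' acyl, C2' OH, C4' OTBS, C6' OMe).

## Retrosynthetic overview

1. Target 16 ⇐ tetrakis-TBS chroman 15 by buffered fluoride.
2. 15 ⇐ homoallylic alcohol 6 + aldehyde 12 + chalcone 11 in one flask: Prins cyclization closes an all-cis oxane whose C4 cation is captured by ring A of 11; silyl triflate/base then moves the benzylic C–O bond from the oxane oxygen to the phenol oxygen, closing the chroman and releasing the carbinol.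
3. 6 ⇐ asymmetric allylation of aldehyde 4 ⇐ Heck arylation of allyl alcohol 2 with aryl iodide 1.
4. 11 ⇐ bis-silylation of helichrysetin 10 ⇐ Claisen–Schmidt condensation of 7 and 8.
5. Ring order: the four benzene rings are bought; oxane ring first, chroman ring second (the oxane is opened again in the same operation).

## Route

Step 1
Reactants: 1 tert-butyl(4-iodophenoxy)dimethylsilane; 2 prop-2-en-1-ol
Product: 4 3-[4-(tert-butyldimethylsilyloxy)phenyl]propanal, via enol 3 (not isolated)
Conditions: Pd(OAc)2 (3 mol%), Bu4NCl (1 equiv), NaHCO3 (2.5 equiv), DMF, 40 °C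
Reagents that add atoms: none
Why: Jeffery-type Heck arylation of allyl alcohol; β-hydride elimination toward the carbinol carbon gives the enol, which tautomerizes to the 3-arylpropanal; no stereocenter is formed.

Step 2
Reactants: 4 3-[4-(tert-butyldimethylsilyloxy)phenyl]propanal
Product: 6 (3R)-1-[4-(tert-butyldimethylsilyloxy)phenyl]hex-5-en-3-ol, via tributylstannyl ether 5 (not isolated)
Conditions: (S)-BINOL (20 mol%), Ti(OiPr)4 (10 mol%), 4 Å MS, CH2Cl2; allylSnBu3 (1.5 equiv), −20 °C, 60 h; aq. NaHCO3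
Reagents that add atoms: allyltributylstannane, C=CC[Sn](CCCC)(CCCC)CCCC
Why: Keck asymmetric allylation; the (S)-BINOL–titanium catalyst delivers allyl to the Si face of the aldehyde (the sense that gives (S)-1-phenylbut-3-en-1-ol from benzaldehyde), which here is the (3R)-alcohol because allyl outranks the arylethyl chain.

Step 3
Reactants: 7 1-(2,4-dihydroxy-6-methoxyphenyl)ethan-1-one; 8 4-hydroxybenzaldehyde
Product: 10 helichrysetin [(E)-1-(2,4-dihydroxy-6-methoxyphenyl)-3-(4-hydroxyphenyl)prop-2-en-1-one], via aldol adduct 9 (not isolated)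
Conditions: KOH (50% aq., 10 equiv), EtOH, rt, 72 h; then 2 M HCl to pH 4
Reagents that add atoms: none
Why: Claisen–Schmidt condensation; E1cB dehydration of the aldol gives the conjugated (E)-enone, and the 6'-methoxy-2'-hydroxy chalcone is isolated in its open form.

Step 4
Reactants: 10 helichrysetin
Product: 11 (E)-1-[4-(tert-butyldimethylsilyloxy)-2-hydroxy-6-methoxyphenyl]-3-[4-(tert-butyldimethylsilyloxy)phenyl]prop-2-en-1-one
Conditions: TBSCl (2.3 equiv), imidazole (5 equiv), DMF, 0 °C to rt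
Reagents that add atoms: tert-butyldimethylsilyl chloride, CC(C)(C)[Si](C)(C)Cl
Why: Selective O-silylation; the two free phenols react while the 2'-hydroxyl, hydrogen-bonded to the carbonyl, stays free, so only the oxygen that must later close the chroman is left open.

Step 5
Reactants: 6 (3R)-1-[4-(tert-butyldimethylsilyloxy)phenyl]hex-5-en-3-ol (1.0 equiv); 11 bis-TBS chalcone (1.5 equiv); 12 4-(tert-butyldimethylsilyloxy)benzaldehyde (1.1 equiv)
Product: 15 (E)-1-[(2R,4S)-5-(TBSO)-2-[4-(TBSO)phenyl]-4-[(2R)-2-hydroxy-4-[4-(TBSO)phenyl]butyl]-7-methoxy-3,4-dihydro-2H-chromen-8-yl]-3-[4-(TBSO)phenyl]prop-2-en-1-one, via all-cis oxane 13 (not isolated), via trimethylsilyl ether 14 (not isolated)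
Conditions: Me3SiOTf (4 equiv), CH2Cl2, −78 °C, 1 h; then 2,6-di-tert-butyl-4-methylpyridine (4.5 equiv), −78 to −20 °C, 3 h; Et3N/MeOH quench; aq. citric acid, THF, 0 °C
Reagents that add atoms: none
Why: Proposed new method: Me3SiOTf turns 6 and 12 into the (E)-oxocarbenium ion, which undergoes Prins cyclization through a chair with both substituents equatorial, and the oxan-4-yl cation is captured equatorially by C3' of 11 (Friedel–Crafts alkylation ortho to the chelated hydroxyl, the site where 2-hydroxy-4,6-dialkoxyaryl ketones are usually halogenated and formylated, while C5' is screened by the in-plane methoxy methyl and the silyl ether), so C4 is set cis to the carbinol substituent from the (3R) centre of 6; once the hindered base is added, excess Me3SiOTf ionizes the p-silyloxybenzylic C–O bond of oxane 13, the oxane oxygen leaves as a silyl ether and the neighbouring phenol oxygen closes the chroman, the proton going irreversibly to the base, through a half-chair with the C4 chain pseudoaxial (no 1,3-allylic strain with the peri C5 silyl ether) and the aryl group pseudoequatorial, which gives the 2,4-trans (2R,4S) ring whatever the C2 configuration of 13; the closest known reactions are the three-component Prins cyclization/Friedel–Crafts arylation to 4-aryloxanes, silyl triflate cleavage of p-alkoxybenzyl ethers, and closure of phenols onto benzylic cations to give flavans.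

Step 6
Reactants: 15 tetrakis-TBS chroman
Product: 16 (E)-1-[(2R,4S)-5-hydroxy-4-[(2R)-2-hydroxy-4-(4-hydroxyphenyl)butyl]-2-(4-hydroxyphenyl)-7-methoxy-3,4-dihydro-2H-chromen-8-yl]-3-(4-hydroxyphenyl)prop-2-en-1-one (target)
Conditions: Bu4NF (6 equiv), AcOH (6 equiv), THF, 0 °C to rt
Reagents that add atoms: none
Why: Fluoride desilylation of the four aryl silyl ethers; the acetic acid buffer keeps the phenols protonated, which avoids both phenoxide-driven quinone methide opening of the 2-(4-hydroxyphenyl)chroman and acid-driven return to the oxane, so no stereocenter is touched.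

## Compound list

1 | tert-butyl(4-iodophenoxy)dimethylsilane | CC(C)(C)[Si](C)(C)Oc1ccc(I)cc1 | starting material
2 | prop-2-en-1-ol | C=CCO | starting material
3 | 3-[4-(tert-butyldimethylsilyloxy)phenyl]prop-1-en-1-ol (enol, not isolated) | OC=CCc1ccc(O[Si](C)(C)C(C)(C)C)cc1 | intermediate
4 | 3-[4-(tert-butyldimethylsilyloxy)phenyl]propanal | O=CCCc1ccc(O[Si](C)(C)C(C)(C)C)cc1 | intermediate
5 | tributyl{[(3R)-1-[4-(tert-butyldimethylsilyloxy)phenyl]hex-5-en-3-yl]oxy}stannane (not isolated) | C=CC[C@H](O[Sn](CCCC)(CCCC)CCCC)CCc1ccc(O[Si](C)(C)C(C)(C)C)cc1 | intermediate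
6 | (3R)-1-[4-(tert-butyldimethylsilyloxy)phenyl]hex-5-en-3-ol | C=CC[C@H](O)CCc1ccc(O[Si](C)(C)C(C)(C)C)cc1 | intermediate
7 | 1-(2,4-dihydroxy-6-methoxyphenyl)ethan-1-one | CC(=O)c1c(O)cc(O)cc1OC | starting material
8 | 4-hydroxybenzaldehyde | O=Cc1ccc(O)cc1 | starting material
9 | 3-hydroxy-1-(2,4-dihydroxy-6-methoxyphenyl)-3-(4-hydroxyphenyl)propan-1-one (racemic, not isolated) | COc1cc(O)cc(O)c1C(=O)CC(O)c1ccc(O)cc1 | intermediate
10 | helichrysetin, (E)-1-(2,4-dihydroxy-6-methoxyphenyl)-3-(4-hydroxyphenyl)prop-2-en-1-one | COc1cc(O)cc(O)c1C(=O)/C=C/c1ccc(O)cc1 | intermediate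
11 | (E)-1-[4-(tert-butyldimethylsilyloxy)-2-hydroxy-6-methoxyphenyl]-3-[4-(tert-butyldimethylsilyloxy)phenyl]prop-2-en-1-one | COc1cc(O[Si](C)(C)C(C)(C)C)cc(O)c1C(=O)/C=C/c1ccc(O[Si](C)(C)C(C)(C)C)cc1 | intermediate
12 | 4-(tert-butyldimethylsilyloxy)benzaldehyde | O=Cc1ccc(O[Si](C)(C)C(C)(C)C)cc1 | starting material
13 | (E)-1-[4-(TBSO)-2-hydroxy-6-methoxy-3-[(2R,4S,6R)-2-[4-(TBSO)phenyl]-6-[2-[4-(TBSO)phenyl]ethyl]oxan-4-yl]phenyl]-3-[4-(TBSO)phenyl]prop-2-en-1-one (all-cis oxane, not isolated) | O1[C@@H](c2ccc(O[Si](C)(C)C(C)(C)C)cc2)C[C@@H](c2c(O)c(C(=O)/C=C/c3ccc(O[Si](C)(C)C(C)(C)C)cc3)c(OC)cc2O[Si](C)(C)C(C)(C)C)C[C@H]1CCc1ccc(O[Si](C)(C)C(C)(C)C)cc1 | intermediate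
14 | trimethylsilyl ether of 15 at the side-chain hydroxyl, same configuration (not isolated) | COc1cc(O[Si](C)(C)C(C)(C)C)c2c(c1C(=O)/C=C/c1ccc(O[Si](C)(C)C(C)(C)C)cc1)O[C@@H](c1ccc(O[Si](C)(C)C(C)(C)C)cc1)C[C@@H]2C[C@H](O[Si](C)(C)C)CCc1ccc(O[Si](C)(C)C(C)(C)C)cc1 | intermediate
15 | (E)-1-[(2R,4S)-5-(TBSO)-2-[4-(TBSO)phenyl]-4-[(2R)-2-hydroxy-4-[4-(TBSO)phenyl]butyl]-7-methoxy-3,4-dihydro-2H-chromen-8-yl]-3-[4-(TBSO)phenyl]prop-2-en-1-one | COc1cc(O[Si](C)(C)C(C)(C)C)c2c(c1C(=O)/C=C/c1ccc(O[Si](C)(C)C(C)(C)C)cc1)O[C@@H](c1ccc(O[Si](C)(C)C(C)(C)C)cc1)C[C@@H]2C[C@H](O)CCc1ccc(O[Si](C)(C)C(C)(C)C)cc1 | intermediate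
16 | (E)-1-[(2R,4S)-5-hydroxy-4-[(2R)-2-hydroxy-4-(4-hydroxyphenyl)butyl]-2-(4-hydroxyphenyl)-7-methoxy-3,4-dihydro-2H-chromen-8-yl]-3-(4-hydroxyphenyl)prop-2-en-1-one (CNP0102599.2) | COc1cc(O)c2c(c1C(=O)/C=C/c1ccc(O)cc1)O[C@@H](c1ccc(O)cc1)C[C@@H]2C[C@H](O)CCc1ccc(O)cc1 | target

## Step count

Total steps: 6. Longest linear sequence: 4 steps (1 → 4 → 6 → 15 → 16, or 7 → 10 → 11 → 15 → 16).

## Three steps most likely to fail

**First risk, step 5.** The ring switch is untested and could stall at oxane 13, since a dialkyl ether with a chelated phenol is the more stable isomer under plain acid. The chalcone, deactivated by its carbonyl, may also capture the cation slowly or partly at C5', and the electron-rich aldehyde invites some 2-oxonia-Cope erosion of enantiomeric purity. The fallback replaces the cationic domino by stepwise ether cleavage and a base-driven Williamson-type closure, which takes the acid equilibrium out of play. It sets out from 13, isolated by quenching the first stage at −78 °C with Et3N. Me3SiBr in CH2Cl2 at −40 °C cleaves the benzylic C–O bond to give (E)-1-[3-[(3S,5R)-1-bromo-1,7-bis[4-(TBSO)phenyl]-5-(trimethylsilyloxy)heptan-3-yl]-4-(TBSO)-2-hydroxy-6-methoxyphenyl]-3-[4-(TBSO)phenyl]prop-2-en-1-one F1 (both C1 epimers). iPr2NEt at −40 to 0 °C then closes the chroman by intramolecular O-alkylation of the phenol, under the same conformational preference for the 2,4-trans ring. The fallback comes back to the route at 14, which the citric acid work-up converts to 15.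

**Second risk, step 3.** Under KOH both partners are phenolates, so the ketone enolizes poorly and the aldehyde is a weak electrophile; low conversion and some flavanone are likely. The fallback is a directed aldol of silyl-protected partners instead of a hydroxide condensation. It sets out from 7: TBSCl (1.1 equiv) and imidazole in CH2Cl2 give 1-[4-(tert-butyldimethylsilyloxy)-2-hydroxy-6-methoxyphenyl]ethan-1-one F2. Its dianion, formed with LiN(SiMe3)2 (2.2 equiv) in THF at −78 °C, adds to 12 to give 3-hydroxy-1-[4-(tert-butyldimethylsilyloxy)-2-hydroxy-6-methoxyphenyl]-3-[4-(tert-butyldimethylsilyloxy)phenyl]propan-1-one F3 (racemic). MsCl and Et3N in CH2Cl2 at 0 °C dehydrate it to the (E)-enone. The fallback comes back to the route at 11, so 10 and step 4 are bypassed.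

**Third risk, step 1.** The Heck arylation of allyl alcohol can give the branched 2-arylpropanal and cinnamyl alcohol as by-products, and the aryl silyl ether may be partly lost in warm DMF with bicarbonate. The fallback separates C–C bond formation from the oxidation-state adjustment. It sets out from 1: Heck coupling with methyl acrylate (Pd(OAc)2, tri-o-tolylphosphine, Et3N, MeCN, 80 °C) gives methyl (E)-3-[4-(tert-butyldimethylsilyloxy)phenyl]prop-2-enoate F4. Hydrogenation (H2, Pd/C, EtOAc) gives methyl 3-[4-(tert-butyldimethylsilyloxy)phenyl]propanoate F5. Reduction with iBu2AlH in CH2Cl2 at −78 °C gives the aldehyde, and the fallback comes back to the route at 4.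

## Further compounds

F1 | step 5 | (E)-1-[3-[(3S,5R)-1-bromo-1,7-bis[4-(tert-butyldimethylsilyloxy)phenyl]-5-(trimethylsilyloxy)heptan-3-yl]-4-(tert-butyldimethylsilyloxy)-2-hydroxy-6-methoxyphenyl]-3-[4-(tert-butyldimethylsilyloxy)phenyl]prop-2-en-1-one (C1 epimers) | BrC(c1ccc(O[Si](C)(C)C(C)(C)C)cc1)C[C@@H](c1c(O)c(C(=O)/C=C/c2ccc(O[Si](C)(C)C(C)(C)C)cc2)c(OC)cc1O[Si](C)(C)C(C)(C)C)C[C@H](O[Si](C)(C)C)CCc1ccc(O[Si](C)(C)C(C)(C)C)cc1
F2 | step 3 | 1-[4-(tert-butyldimethylsilyloxy)-2-hydroxy-6-methoxyphenyl]ethan-1-one | CC(=O)c1c(O)cc(O[Si](C)(C)C(C)(C)C)cc1OC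
F3 | step 3 | 3-hydroxy-1-[4-(tert-butyldimethylsilyloxy)-2-hydroxy-6-methoxyphenyl]-3-[4-(tert-butyldimethylsilyloxy)phenyl]propan-1-one (racemic) | COc1cc(O[Si](C)(C)C(C)(C)C)cc(O)c1C(=O)CC(O)c1ccc(O[Si](C)(C)C(C)(C)C)cc1
F4 | step 1 | methyl (E)-3-[4-(tert-butyldimethylsilyloxy)phenyl]prop-2-enoate | COC(=O)/C=C/c1ccc(O[Si](C)(C)C(C)(C)C)cc1
F5 | step 1 | methyl 3-[4-(tert-butyldimethylsilyloxy)phenyl]propanoate | COC(=O)CCc1ccc(O[Si](C)(C)C(C)(C)C)cc1
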